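## Retrosynthetic overview

1. Target tetramer 11 (the all-(4β→8)-linked (−)-epicatechin tetramer of the cinnamtannin family) ⇐ 10 by one global hydrogenolysis, which removes twenty benzyl ethers and the C8 bromine cap.
2. 10 ⇐ 6 + 8: the central C4(unit 2)–C8(unit 3) bond is made by a new one-pot C–H/C–H coupling (DDQ, then Yb(OTf)3), with 6 as the C4–H partner and 8 as the C8–H nucleophile.
3. 8 ⇐ 6 (Br → H); 6 ⇐ 5 + 3 by Friedel–Crafts C4–C8 coupling, 4β by substrate control, with the C8 bromine blocking self-condensation.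
4. 5 ⇐ 4 ⇐ 3 ⇐ 2 ⇐ (−)-epicatechin 1, by benzylation, C8 bromination and DDQ C4–H alkoxylation.
5. No ring is built. The four chroman cores (rings A, B, C) and all C2/C3 stereocentres come intact from 1. The outer interflavan bonds (units 1–2 and 3–4) are formed first in one reaction, then the central bond (units 2–3).

Assumption: (−)-epicatechin is bought as the single (2R,3R) enantiomer and is the only source of the C2/C3 stereocentres; reagents are given by name and SMILES and carry no compound number.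

Units are counted from the top: unit 1 has the free C8, unit 4 has CH2 at C4.

## Route

Step 1
Reactants: 1 (−)-epicatechin
Product: 2 tetra-O-benzylepicatechin (5,7,3',4'-O-benzyl; 3-OH free)
Conditions: BnBr (4.4 equiv), K2CO3 (4.6 equiv), DMF, Ar, −20 °C to rt, 24 h
Reagents that add atoms: benzyl bromide, BrCc1ccccc1
Why: Williamson ether synthesis in which K2CO3 alkylates the four phenols but not the secondary 3-OH, and low temperature under argon avoids C2 epimerisation and C-benzylation, so no stereocentre is touched.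

Step 2
Reactants: 2 tetra-O-benzylepicatechin
Product: 3 penta-O-benzylepicatechin
Conditions: NaH (1.5 equiv), BnBr (1.5 equiv), n-Bu4NI (0.1 equiv), THF/DMF, 0 °C to rt
Reagents that add atoms: benzyl bromide, BrCc1ccccc1
Why: Williamson ether synthesis of the secondary alkoxide, which is safe for C2 because with all phenols capped no quinone-methide ring-opening pathway exists.

Step 3
Reactants: 3 penta-O-benzylepicatechin
Product: 4 penta-O-benzyl-8-bromoepicatechin
Conditions: NBS (1.05 equiv), CH2Cl2, −78 °C to 0 °C, dark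
Reagents that add atoms: N-bromosuccinimide, O=C1CCC(=O)N1Br
Why: Electrophilic aromatic substitution in which ring A (a phloroglucinol triether) is far more electron-rich than ring B and reacts at C8, installing the bromine that later serves as the cap against self-condensation.

Step 4
Reactants: 4 penta-O-benzyl-8-bromoepicatechin
Product: 5 penta-O-benzyl-8-bromo-4β-(2-ethoxyethoxy)epicatechin
Conditions: DDQ (2 equiv), HOCH2CH2OEt (5 equiv), CH2Cl2, rt
Reagents that add atoms: 2-ethoxyethanol, CCOCCO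
Why: Benzylic C–H oxidation by DDQ hydride abstraction, in which the ring A-stabilised C4 cation is trapped by the alcohol on the face anti to the α-oriented 3-OBn and 2-aryl groups to give the 4β (4S) ether.

Step 5
Reactants: 5 penta-O-benzyl-8-bromo-4β-(2-ethoxyethoxy)epicatechin, 3 penta-O-benzylepicatechin
Product: 6 deca-O-benzyl-8-bromo-(4β→8) epicatechin dimer
Conditions: 3 (1.5 equiv), TMSOTf (0.2 equiv), 4 Å MS, CH2Cl2, −78 °C; then aq. NaHCO3
Reagents that add atoms: none
Why: Lewis acid-mediated Friedel–Crafts alkylation (SN1) in which TMSOTf ionises the 4-alkoxy group, C8 of 3 adds to the planar cation anti to 3-OBn and the 2-aryl group to set the 4β (3,4-trans) interflavan stereocentre, and the C8 bromine of 5 blocks its own ring A so no oligomer forms.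

Step 6
Reactants: 6 deca-O-benzyl-8-bromo-(4β→8) epicatechin dimer
Product: 8 deca-O-benzyl-(4β→8) epicatechin dimer, via 8-lithio dimer 7 (not isolated)
Conditions: n-BuLi (1.2 equiv), THF, −78 °C, 10 min; then MeOH, −78 °C to rt
Reagents that add atoms: none
Why: Bromine–lithium exchange followed by protonation, where exchange at −78 °C outruns benzylic deprotonation, the aryllithium is stabilised by its two flanking ether oxygens, and the methanol quench frees C8–H without touching any stereocentre.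

Step 7
Reactants: 6 deca-O-benzyl-8-bromo-(4β→8) epicatechin dimer, 8 deca-O-benzyl-(4β→8) epicatechin dimer
Product: 10 icosa-O-benzyl-8-bromo-(4β→8) epicatechin tetramer, via quinol ether 9 (not isolated)
Conditions: 6 (1.0 equiv), DDQ (0.95 equiv), 4 Å MS, CH2Cl2, 0 °C, dark, 1 h; then 8 (1.0 equiv), Yb(OTf)3 (10 mol %), −20 °C to rt
Reagents that add atoms: none
Why: Proposed new method: a one-pot cross-dehydrogenative C4–H/C8–H interflavan coupling in which DDQ, with no trapping alcohol present, abstracts the pseudo-axial hydride at the only CH2 benzylic to a trioxygenated ring A (C4 of the lower unit of 6; the upper C4–H is a shielded methine held near the plane of its flanking rings), the ion pair collapses to the 4β quinol ether 9, which the C8 bromine cap keeps from arylating itself, and Yb(OTf)3 then re-ionises this electron-poor aryloxide so that C8 of the upper unit of 8 adds to the planar cation anti to the α-oriented 3-OBn and 2-aryl groups, setting the new 4β (3,4-trans) stereocentre and releasing only DDQH2; because the oxidant is spent before 8 is added, the C4–H2 of 8 is never oxidised and 1:1 stoichiometry stops growth at the tetramer; the closest known reaction types are DDQ-mediated C4–H alkoxylation of benzylated flavans, DDQ cross-dehydrogenative arylation of benzylic ethers such as isochromans, and Lewis acid Friedel–Crafts coupling of 4-alkoxyflavans.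

Step 8
Reactants: 10 icosa-O-benzyl-8-bromo-(4β→8) epicatechin tetramer
Product: 11 target tetramer, epicatechin-(4β→8)-epicatechin-(4β→8)-epicatechin-(4β→8)-epicatechin
Conditions: H2 (1 atm), Pd(OH)2/C, NaOAc (1.5 equiv), THF/MeOH/H2O (20:1:1), rt; Sephadex LH-20, lyophilise
Reagents that add atoms: none
Why: Heterogeneous catalytic hydrogenolysis, in which Pd(OH)2/C cleaves all twenty benzylic C–O bonds and the aryl C–Br bond while NaOAc buffers the HBr, leaving the acid-labile interflavan bonds and all eleven stereocentres untouched.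

## Compound list

1 | (−)-epicatechin, (2R,3R)-2-(3,4-dihydroxyphenyl)chromane-3,5,7-triol | Oc1cc(O)c2c(c1)O[C@H](c1ccc(O)c(O)c1)[C@H](O)C2 | starting material

2 | tetra-O-benzylepicatechin, (2R,3R)-5,7-bis(benzyloxy)-2-[3,4-bis(benzyloxy)phenyl]chroman-3-ol | c1ccccc1COc1cc(OCc3ccccc3)c2c(c1)O[C@H](c1ccc(OCc3ccccc3)c(OCc3ccccc3)c1)[C@H](O)C2 | intermediate

3 | penta-O-benzylepicatechin, (2R,3R)-3,5,7-tris(benzyloxy)-2-[3,4-bis(benzyloxy)phenyl]chromane | c1ccccc1COc1cc(OCc3ccccc3)c2c(c1)O[C@H](c1ccc(OCc3ccccc3)c(OCc3ccccc3)c1)[C@H](OCc1ccccc1)C2 | intermediate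

4 | penta-O-benzyl-8-bromoepicatechin, the (2R,3R) C8-bromo derivative of 3 | c1ccccc1COc1cc(OCc3ccccc3)c2c(c1Br)O[C@H](c1ccc(OCc3ccccc3)c(OCc3ccccc3)c1)[C@H](OCc1ccccc1)C2 | intermediate

5 | penta-O-benzyl-8-bromo-4β-(2-ethoxyethoxy)epicatechin, (2R,3R,4S), 4-alkoxy trans to 3-OBn | c1ccccc1COc1cc(OCc3ccccc3)c2c(c1Br)O[C@H](c1ccc(OCc3ccccc3)c(OCc3ccccc3)c1)[C@H](OCc1ccccc1)[C@H]2OCCOCC | intermediate

6 | deca-O-benzyl-8-bromo-(4β→8) epicatechin dimer, [penta-O-benzyl-8-bromoepicatechin]-(4β→8)-[penta-O-benzylepicatechin]; both units 2R,3R, interflavan bond β and trans to the upper 3-OBn, Br at C8 of the upper unit | c1ccccc1COc1cc(OCc3ccccc3)c2c(c1Br)O[C@H](c1ccc(OCc3ccccc3)c(OCc3ccccc3)c1)[C@H](OCc1ccccc1)[C@H]2c1c(OCc3ccccc3)cc(OCc3ccccc3)c2c1O[C@H](c1ccc(OCc3ccccc3)c(OCc3ccccc3)c1)[C@H](OCc1ccccc1)C2 | intermediate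

7 | 8-lithio dimer, 6 with Li in place of Br at C8 of the upper unit | c1ccccc1COc1cc(OCc3ccccc3)c2c(c1[Li])O[C@H](c1ccc(OCc3ccccc3)c(OCc3ccccc3)c1)[C@H](OCc1ccccc1)[C@H]2c1c(OCc3ccccc3)cc(OCc3ccccc3)c2c1O[C@H](c1ccc(OCc3ccccc3)c(OCc3ccccc3)c1)[C@H](OCc1ccccc1)C2 | intermediate (not isolated)

8 | deca-O-benzyl-(4β→8) epicatechin dimer, [penta-O-benzylepicatechin]-(4β→8)-[penta-O-benzylepicatechin], free C8–H on the upper unit | c1ccccc1COc1cc(OCc3ccccc3)c2c(c1)O[C@H](c1ccc(OCc3ccccc3)c(OCc3ccccc3)c1)[C@H](OCc1ccccc1)[C@H]2c1c(OCc3ccccc3)cc(OCc3ccccc3)c2c1O[C@H](c1ccc(OCc3ccccc3)c(OCc3ccccc3)c1)[C@H](OCc1ccccc1)C2 | intermediate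

9 | quinol ether, 6 carrying a 4β-(2,3-dichloro-5,6-dicyano-4-hydroxyphenoxy) group at C4 of the lower unit, trans to its 3-OBn | c1ccccc1COc1cc(OCc3ccccc3)c2c(c1Br)O[C@H](c1ccc(OCc3ccccc3)c(OCc3ccccc3)c1)[C@H](OCc1ccccc1)[C@H]2c1c(OCc3ccccc3)cc(OCc3ccccc3)c2c1O[C@H](c1ccc(OCc3ccccc3)c(OCc3ccccc3)c1)[C@H](OCc1ccccc1)[C@H]2Oc1c(Cl)c(Cl)c(O)c(C#N)c1C#N | intermediate (not isolated)

10 | icosa-O-benzyl-8-bromo-(4β→8) epicatechin tetramer, four penta-O-benzylepicatechin units (each 2R,3R) joined by three 4β→8 bonds, Br at C8 of unit 1 | c1ccccc1COc1cc(OCc3ccccc3)c2c(c1Br)O[C@H](c1ccc(OCc3ccccc3)c(OCc3ccccc3)c1)[C@H](OCc1ccccc1)[C@H]2c1c(OCc3ccccc3)cc(OCc3ccccc3)c2c1O[C@H](c1ccc(OCc3ccccc3)c(OCc3ccccc3)c1)[C@H](OCc1ccccc1)[C@H]2c1c(OCc3ccccc3)cc(OCc3ccccc3)c2c1O[C@H](c1ccc(OCc3ccccc3)c(OCc3ccccc3)c1)[C@H](OCc1ccccc1)[C@H]2c1c(OCc3ccccc3)cc(OCc3ccccc3)c2c1O[C@H](c1ccc(OCc3ccccc3)c(OCc3ccccc3)c1)[C@H](OCc1ccccc1)C2 | intermediate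

11 | target tetramer, epicatechin-(4β→8)-epicatechin-(4β→8)-epicatechin-(4β→8)-epicatechin, every unit 2R,3R and every interflavan bond β | Oc1cc(O)c2c(c1)O[C@H](c1ccc(O)c(O)c1)[C@H](O)[C@H]2c1c(O)cc(O)c2c1O[C@H](c1ccc(O)c(O)c1)[C@H](O)[C@H]2c1c(O)cc(O)c2c1O[C@H](c1ccc(O)c(O)c1)[C@H](O)[C@H]2c1c(O)cc(O)c2c1O[C@H](c1ccc(O)c(O)c1)[C@H](O)C2 | target

## Step count and risks

Total steps: 8. Longest linear sequence: 8 (1 → 2 → 3 → 4 → 5 → 6 → 8 → 10 → 11; compound 6 is used twice).

Three steps most likely to fail: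

**Step 7 (the proposed new coupling).** The cation or quinol ether from 6 may decay by loss of H3 or by over-oxidation before 8 is added, or leftover DDQ may oxidise 8. The fallback uses known chemistry, sets out from 6 and comes back at 10. Compound 6 is oxidised with DDQ in the presence of 2-ethoxyethanol (CH2Cl2, rt), which traps the cation at once and gives the isolable deca-O-benzyl-8-bromo-4β-(2-ethoxyethoxy) epicatechin dimer F1. F1 and 8 (1:1) are then condensed with Yb(OTf)3 in CH2Cl2 (or TMSOTf at −78 °C) to give 10 by the same Friedel–Crafts logic as step 5.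

**Step 8 (global hydrogenolysis).** Twenty benzyl groups may not all come off, bromide may poison the catalyst, or HBr may cleave interflavan bonds. The fallback sets out from 10 and comes back at 11, separating the two tasks. The bromine is first removed by radical chain reduction (Bu3SnH, AIBN, PhMe, 90 °C) to give the icosa-O-benzyl-(4β→8) epicatechin tetramer F3. F3 is then hydrogenolysed under neutral, halide-free conditions (H2, Pd(OH)2/C, THF/MeOH/H2O) to 11.

**Step 6 (bromine–lithium exchange on a decabenzyl dimer).** The aryllithium may translocate to a benzylic position or undergo Wittig-type rearrangement. The fallback sets out from 3 and comes back at 8, with no bromide and no organolithium. Compound 3 is oxidised with DDQ and 2-ethoxyethanol (CH2Cl2, rt) to penta-O-benzyl-4β-(2-ethoxyethoxy)epicatechin F2. F2 is condensed with an excess of 3 (3 equiv, TMSOTf, CH2Cl2, −78 °C); the excess suppresses oligomers and is recovered, and the product is 8.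

## Further compounds

F1 | step 7 | deca-O-benzyl-8-bromo-4β-(2-ethoxyethoxy) epicatechin dimer (ether at C4 of the lower unit, trans to its 3-OBn) | c1ccccc1COc1cc(OCc3ccccc3)c2c(c1Br)O[C@H](c1ccc(OCc3ccccc3)c(OCc3ccccc3)c1)[C@H](OCc1ccccc1)[C@H]2c1c(OCc3ccccc3)cc(OCc3ccccc3)c2c1O[C@H](c1ccc(OCc3ccccc3)c(OCc3ccccc3)c1)[C@H](OCc1ccccc1)[C@H]2OCCOCC

F2 | step 6 | penta-O-benzyl-4β-(2-ethoxyethoxy)epicatechin, (2R,3R,4S) | c1ccccc1COc1cc(OCc3ccccc3)c2c(c1)O[C@H](c1ccc(OCc3ccccc3)c(OCc3ccccc3)c1)[C@H](OCc1ccccc1)[C@H]2OCCOCC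

F3 | step 8 | icosa-O-benzyl-(4β→8) epicatechin tetramer (10 with H in place of Br) | c1ccccc1COc1cc(OCc3ccccc3)c2c(c1)O[C@H](c1ccc(OCc3ccccc3)c(OCc3ccccc3)c1)[C@H](OCc1ccccc1)[C@H]2c1c(OCc3ccccc3)cc(OCc3ccccc3)c2c1O[C@H](c1ccc(OCc3ccccc3)c(OCc3ccccc3)c1)[C@H](OCc1ccccc1)[C@H]2c1c(OCc3ccccc3)cc(OCc3ccccc3)c2c1O[C@H](c1ccc(OCc3ccccc3)c(OCc3ccccc3)c1)[C@H](OCc1ccccc1)[C@H]2c1c(OCc3ccccc3)cc(OCc3ccccc3)c2c1O[C@H](c1ccc(OCc3ccccc3)c(OCc3ccccc3)c1)[C@H](OCc1ccccc1)C2
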